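**Retrosynthetic overview**
1. Last bond: C16–triketone ring, by Knoevenagel condensation and conjugate reduction between a C1-formyl eudesman-4-ol and isovalerylfilicinic acid (made separately from phloroglucinol by acylation and dearomatising gem-dimethylation).
2. The aldehyde and the C4 carbinol arise together from an epoxy Weinreb amide in one hydride step; the epoxide comes from a Δ3 alkene made by reductive 1,3-transposition of an allylic alcohol, which also sets the trans ring fusion.
3. The precursor enone is cut at C4=C5 (intramolecular aldol condensation, closure of ring A) and at C10–C1 (auxiliary-controlled Michael addition), i.e. a Robinson annulation of two separately made pieces.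
4. Pieces: (S)-carvone → dihydrocarvone → (S)-1-phenylethylamine imine (ring B, C7 from the chiral pool); 2-ethylfuran → (E)-4-oxohex-2-enoic Weinreb amide (C1–C4, C15, C16).
5. Ring order: ring B comes with carvone, ring A closes by the aldol, and the triketone ring is made from the arene and attached last.

Assumption: eudesmane numbering is used for the decalin (C1 bears the CH2 link, C4 the carbinol, C5/C10 the ring fusion, C7 the isopropenyl group), and the triketone is treated as a freely interconverting tautomer set of which the given dienol is one member.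

**Route**

Step 1
Reactants: 1 (S)-(+)-carvone
Product: 2 (−)-dihydrocarvone
Conditions: Zn dust, KOH, MeOH/H2O (4:1), reflux, 4 h
Reagents that add atoms: none
Why: Dissolving-metal conjugate reduction of the enone leaves the isolated isopropenyl group and the C7 stereocentre untouched, and the trans/cis mixture at the new α-methyl centre is inconsequential because that carbon becomes sp2 in the enamine of step 5.

Step 2
Reactants: 2 (−)-dihydrocarvone
Product: 3 (S)-1-phenylethyl imine of dihydrocarvone
Conditions: (S)-(−)-1-phenylethylamine (1.05 equiv), TsOH·H2O (1 mol %), toluene, Dean–Stark, reflux; used crude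
Reagents that add atoms: (S)-1-phenylethylamine, C[C@H](N)c1ccccc1
Why: Acid-catalysed imine condensation with azeotropic water removal installs the chiral auxiliary that controls the quaternary centre through the secondary-enamine tautomer.

Step 3
Reactants: 4 2-ethylfuran
Product: 7 (E)-4-oxohex-2-enoic acid, via (Z)-4-oxohex-2-enal 5 (not isolated), via (E)-4-oxohex-2-enal 6 (not isolated)
Conditions: NBS, NaHCO3, acetone/H2O (10:1), −15 °C; pyridine, rt; then NaClO2, NaH2PO4, 2-methyl-2-butene, t-BuOH/H2O, rt (one pot)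
Reagents that add atoms: water, O; NaClO2 (sodium chlorite), [Na+].[O-]Cl=O
Why: Bromonium-induced oxidative ring opening of the furan gives the cis-enedicarbonyl, pyridine isomerises it to the E isomer, and Pinnick oxidation converts the aldehyde into the acid without touching the enone.

Step 4
Reactants: 7 (E)-4-oxohex-2-enoic acid
Product: 8 (E)-N-methoxy-N-methyl-4-oxohex-2-enamide
Conditions: MeNHOMe·HCl, EDC·HCl, N-methylmorpholine, CH2Cl2, 0 °C to rt
Reagents that add atoms: N,O-dimethylhydroxylamine hydrochloride, CNOC.Cl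
Why: Carbodiimide amide coupling gives the Weinreb amide, a latent aldehyde for C16, and the weakly basic amine does not add to the enone at 0 °C.

Step 5
Reactants: 3 (S)-1-phenylethyl imine of dihydrocarvone; 8 (E)-N-methoxy-N-methyl-4-oxohex-2-enamide
Product: 11 enone Weinreb amide (1S,6S,8aR)-N-methoxy-N,4,8a-trimethyl-3-oxo-6-(prop-1-en-2-yl)-1,2,3,5,6,7,8,8a-octahydronaphthalene-1-carboxamide, via Michael adduct imine 9 (not isolated), via diketone 10 (not isolated)
Conditions: 8 (1.2 equiv), THF, 45 °C, 72 h; 20% aq AcOH, rt, 2 h; then NaOMe, MeOH, rt (crude carried through without purification)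
Reagents that add atoms: none
Why: A d'Angelo-type asymmetric Michael addition of the more substituted secondary enamine (aza-ene-like chair transition state, attack β to the ketone on the face anti to the auxiliary phenyl) sets C10 with methyl cis to isopropenyl, the ketone-endo/amide-exo arrangement sets C1 with the amide cis to that methyl, and after imine hydrolysis an intramolecular aldol condensation (Robinson annulation) closes ring A at C4–C5.

Step 6
Reactants: 11 enone Weinreb amide
Product: 12 allylic alcohol (1S,3R,6S,8aR)-3-hydroxy-N-methoxy-N,4,8a-trimethyl-6-(prop-1-en-2-yl)-1,2,3,5,6,7,8,8a-octahydronaphthalene-1-carboxamide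
Conditions: NaBH4, CeCl3·7H2O, MeOH, −40 °C
Reagents that add atoms: none
Why: In this Luche 1,2-reduction, axial hydride delivery anti to the angular methyl gives the pseudo-equatorial C3 alcohol cis to that methyl, and NaBH4 does not reduce the Weinreb amide.

Step 7
Reactants: 12 allylic alcohol
Product: 15 Δ3-alkene Weinreb amide (1S,4aR,6S,8aS)-N-methoxy-N,4,8a-trimethyl-6-(prop-1-en-2-yl)-1,2,4a,5,6,7,8,8a-octahydronaphthalene-1-carboxamide, via N-allylic sulfonylhydrazine 13 (not isolated), via allylic diazene 14 (not isolated)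
Conditions: PPh3, DEAD, 2-nitrobenzenesulfonylhydrazide (NBSH), N-methylmorpholine, −30 °C, then 23 °C
Reagents that add atoms: none
Why: In this Myers reductive 1,3-transposition, Mitsunobu displacement inverts C3, loss of sulfinic acid gives the allylic diazene, and its retro-ene loss of N2 delivers hydrogen to C5 on the face anti to the angular methyl, which sets the trans ring fusion and moves the alkene to C3=C4.

Step 8
Reactants: 15 Δ3-alkene Weinreb amide
Product: 16 epoxy Weinreb amide (1S,3S,4R,4aS,6S,8aS)-3,4-epoxy-N-methoxy-N,4,8a-trimethyl-6-(prop-1-en-2-yl)decahydronaphthalene-1-carboxamide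
Conditions: mCPBA (1.05 equiv), CH2Cl2, −20 to 0 °C
Reagents that add atoms: mCPBA, O=C(OO)c1cccc(Cl)c1
Why: In this Prilezhaev epoxidation the trisubstituted ring alkene reacts roughly ten times faster than the 1,1-disubstituted isopropenyl group, and the peracid approaches anti to the axial angular methyl, which puts the C4 oxygen on the face needed for the carbinol.

Step 9
Reactants: 16 epoxy Weinreb amide
Product: 18 hydroxy aldehyde (1S,4S,4aS,6S,8aS)-4-hydroxy-4,8a-dimethyl-6-(prop-1-en-2-yl)decahydronaphthalene-1-carbaldehyde, via chelated hemiaminal 17 (not isolated)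
Conditions: LiAlH4 (3 equiv), THF, 0 °C to rt; Na2SO4·10H2O quench at 0 °C
Reagents that add atoms: none
Why: Hydride opens the epoxide by SN2 attack at the less substituted C3, so C4 keeps its oxygen and its methyl ends axial, while the Weinreb amide stops at the aluminium-chelated hemiaminal, which releases the aldehyde on work-up with C1 untouched.

Step 10
Reactants: 19 phloroglucinol; 20 isovaleryl chloride
Product: 21 3-methyl-1-(2,4,6-trihydroxyphenyl)butan-1-one
Conditions: AlCl3 (3.5 equiv), PhNO2, 65 °C; aq HCl work-up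
Reagents that add atoms: none
Why: Friedel–Crafts C-acylation of the highly activated arene stops after one acyl group because the ketone deactivates the ring.

Step 11
Reactants: 21 3-methyl-1-(2,4,6-trihydroxyphenyl)butan-1-one
Product: 22 isovalerylfilicinic acid 3,5-dihydroxy-6,6-dimethyl-2-(3-methylbutanoyl)cyclohexa-2,4-dien-1-one
Conditions: MeI (2.2 equiv), NaOMe (3 equiv), MeOH, 0 °C to rt; aq HCl work-up; chromatography
Reagents that add atoms: iodomethane, CI
Why: Dearomatising double C-alkylation of the phenolate at one ring carbon gives the gem-dimethyl triketone and leaves a single nucleophilic ring CH for the union.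

Step 12
Reactants: 18 hydroxy aldehyde; 22 isovalerylfilicinic acid
Product: 24 target CNP0490948.1, via alkylidene triketone 23 (not isolated)
Conditions: L-proline (20 mol %), Hantzsch ester (1.2 equiv), CH2Cl2, rt to 40 °C
Reagents that add atoms: none
Why: This organocatalytic reductive alkylation (Knoevenagel condensation, then conjugate hydride transfer from the Hantzsch ester to the alkylidene triketone) forms the CH2 link at the only free ring carbon and leaves C1, the tertiary alcohol and the isopropenyl group unchanged.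

**Compound list**
1 | (S)-(+)-carvone, (5S)-2-methyl-5-(prop-1-en-2-yl)cyclohex-2-en-1-one | C=C(C)[C@H]1CC=C(C)C(=O)C1 | starting material
2 | (−)-dihydrocarvone, (2S,5S)-2-methyl-5-(prop-1-en-2-yl)cyclohexan-1-one (contains some 2R epimer) | C=C(C)[C@H]1CC[C@H](C)C(=O)C1 | intermediate
3 | (1S)-N-[(2S,5S)-2-methyl-5-(prop-1-en-2-yl)cyclohexylidene]-1-phenylethan-1-amine | C=C(C)[C@H]1CC[C@H](C)C(=N[C@@H](C)c2ccccc2)C1 | intermediate
4 | 2-ethylfuran | CCc1ccco1 | starting material
5 | (Z)-4-oxohex-2-enal | CCC(=O)/C=C\C=O | intermediate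
6 | (E)-4-oxohex-2-enal | CCC(=O)/C=C/C=O | intermediate
7 | (E)-4-oxohex-2-enoic acid | CCC(=O)/C=C/C(=O)O | intermediate
8 | (E)-N-methoxy-N-methyl-4-oxohex-2-enamide | CCC(=O)/C=C/C(=O)N(C)OC | intermediate
9 | (2S)-N-methoxy-N-methyl-2-[(1R,4S)-1-methyl-2-{[(1S)-1-phenylethyl]imino}-4-(prop-1-en-2-yl)cyclohexyl]-4-oxohexanamide | C=C(C)[C@H]1CC[C@](C)([C@H](CC(=O)CC)C(=O)N(C)OC)C(=N[C@@H](C)c2ccccc2)C1 | intermediate
10 | (2S)-N-methoxy-N-methyl-2-[(1R,4S)-1-methyl-2-oxo-4-(prop-1-en-2-yl)cyclohexyl]-4-oxohexanamide | C=C(C)[C@H]1CC[C@](C)([C@H](CC(=O)CC)C(=O)N(C)OC)C(=O)C1 | intermediate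
11 | (1S,6S,8aR)-N-methoxy-N,4,8a-trimethyl-3-oxo-6-(prop-1-en-2-yl)-1,2,3,5,6,7,8,8a-octahydronaphthalene-1-carboxamide | C=C(C)[C@H]1CC[C@]2(C)[C@@H](C(=O)N(C)OC)CC(=O)C(C)=C2C1 | intermediate
12 | (1S,3R,6S,8aR)-3-hydroxy-N-methoxy-N,4,8a-trimethyl-6-(prop-1-en-2-yl)-1,2,3,5,6,7,8,8a-octahydronaphthalene-1-carboxamide | C=C(C)[C@H]1CC[C@]2(C)[C@@H](C(=O)N(C)OC)C[C@@H](O)C(C)=C2C1 | intermediate
13 | (1S,3S,6S,8aR)-N-methoxy-N,4,8a-trimethyl-3-[1-(2-nitrobenzenesulfonyl)hydrazin-1-yl]-6-(prop-1-en-2-yl)-1,2,3,5,6,7,8,8a-octahydronaphthalene-1-carboxamide | C=C(C)[C@H]1CC[C@]2(C)[C@@H](C(=O)N(C)OC)C[C@H](N(N)S(=O)(=O)c3ccccc3[N+](=O)[O-])C(C)=C2C1 | intermediate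
14 | (1S,3S,6S,8aR)-3-diazenyl-N-methoxy-N,4,8a-trimethyl-6-(prop-1-en-2-yl)-1,2,3,5,6,7,8,8a-octahydronaphthalene-1-carboxamide | C=C(C)[C@H]1CC[C@]2(C)[C@@H](C(=O)N(C)OC)C[C@H](N=N)C(C)=C2C1 | intermediate
15 | (1S,4aR,6S,8aS)-N-methoxy-N,4,8a-trimethyl-6-(prop-1-en-2-yl)-1,2,4a,5,6,7,8,8a-octahydronaphthalene-1-carboxamide | C=C(C)[C@H]1CC[C@]2(C)[C@@H](C(=O)N(C)OC)CC=C(C)[C@H]2C1 | intermediate
16 | (1S,3S,4R,4aS,6S,8aS)-3,4-epoxy-N-methoxy-N,4,8a-trimethyl-6-(prop-1-en-2-yl)decahydronaphthalene-1-carboxamide (oxirane oxygen anti to the angular methyl) | C=C(C)[C@H]1CC[C@]2(C)[C@@H](C(=O)N(C)OC)C[C@@H]3O[C@]3(C)[C@H]2C1 | intermediate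
17 | N-methoxy-N-methyl hemiaminal of 18, present as its aluminium chelate (drawn as the free carbinolamine, carbinol carbon undefined) | C=C(C)[C@H]1CC[C@]2(C)[C@@H](C(O)N(C)OC)CC[C@](C)(O)[C@H]2C1 | intermediate
18 | (1S,4S,4aS,6S,8aS)-4-hydroxy-4,8a-dimethyl-6-(prop-1-en-2-yl)decahydronaphthalene-1-carbaldehyde | C=C(C)[C@H]1CC[C@]2(C)[C@@H](C=O)CC[C@](C)(O)[C@H]2C1 | intermediate
19 | phloroglucinol, benzene-1,3,5-triol | Oc1cc(O)cc(O)c1 | starting material
20 | isovaleryl chloride, 3-methylbutanoyl chloride | CC(C)CC(=O)Cl | starting material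
21 | 3-methyl-1-(2,4,6-trihydroxyphenyl)butan-1-one | CC(C)CC(=O)c1c(O)cc(O)cc1O | intermediate
22 | isovalerylfilicinic acid, 3,5-dihydroxy-6,6-dimethyl-2-(3-methylbutanoyl)cyclohexa-2,4-dien-1-one | CC(C)CC(=O)C1=C(O)C=C(O)C(C)(C)C1=O | intermediate
23 | alkylidene triketone from 18 and 22 (Knoevenagel adduct, alkene geometry undefined) | C=C(C)[C@H]1CC[C@]2(C)[C@@H](C=C3C(=O)C(C)(C)C(=O)C(C(=O)CC(C)C)=C3O)CC[C@](C)(O)[C@H]2C1 | intermediate
24 | 3,5-dihydroxy-4-{[(1R,4S,4aS,6S,8aR)-4-hydroxy-4,8a-dimethyl-6-(prop-1-en-2-yl)decahydronaphthalen-1-yl]methyl}-6,6-dimethyl-2-(3-methylbutanoyl)cyclohexa-2,4-dien-1-one | C=C(C)[C@H]1CC[C@]2(C)[C@@H](CC3=C(O)C(C)(C)C(=O)C(C(=O)CC(C)C)=C3O)CC[C@](C)(O)[C@H]2C1 | target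

**Step count**
Total steps: 12.
Longest linear sequence: 8 steps (1, 2, 5, 6, 7, 8, 9, 12; the path 3, 4, 5, 6, 7, 8, 9, 12 is equally long).

**Steps most likely to fail, with fallbacks**

Step 5 (the most uncertain). The Michael addition must join a quaternary and a tertiary carbon using a β-substituted acceptor, for which the imine method has much less precedent than for vinyl ketones. The congested adduct may also undergo retro-Michael cleavage under methoxide. The fallback uses a more electrophilic fumarate-type ester acceptor and installs the amide after ring closure. Setting out from acid 7, allyl bromide/K2CO3 in DMF gives allyl (E)-4-oxohex-2-enoate F1. Addition to imine 3 in THF at rt gives the Michael adduct imine F2, and aqueous AcOH releases the diketo ester F3. Ring A is then closed by an amine–acid catalysed aldol condensation (piperidine, AcOH, toluene, 80 °C; no alkoxide, so no transesterification and less retro-Michael) to the enone allyl ester F4. Pd(PPh3)4 with morpholine in THF removes the allyl group to give the enone acid F5. Coupling with MeNHOMe·HCl (EDC·HCl, N-methylmorpholine) then comes back to the route at 11.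

Step 7. Mitsunobu displacement at a secondary allylic carbinol next to a tetrasubstituted alkene may be slow or lead to elimination. The fallback is a palladium-catalysed formate hydrogenolysis. Setting out from 12, formic acetic anhydride and pyridine at 0 °C give the allylic formate F6. Pd(OAc)2/PBu3 in dioxane (rt to 60 °C) then ionises it with inversion, so palladium sits anti to the angular methyl, and transfers hydride from the metal to the more substituted allyl terminus C5. This gives the same trans-fused Δ3 alkene and comes back to the route at 15.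

Step 9. The epoxide has to open at C3 against the trans-diaxial preference, which may need warming, and the chelated hemiaminal may then collapse and be over-reduced. The fallback reduces fully and re-oxidises. Setting out from 16, LiAlH4 in refluxing THF gives the diol [(1S,4S,4aS,6S,8aR)-4-hydroxy-4,8a-dimethyl-6-(prop-1-en-2-yl)decahydronaphthalen-1-yl]methanol F7. Selective oxidation of the primary alcohol with catalytic TEMPO and PhI(OAc)2 in CH2Cl2 (the tertiary alcohol and the alkene are inert) comes back to the route at 18.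

**Further compounds**
F1 | step 5 | allyl (E)-4-oxohex-2-enoate | C=CCOC(=O)/C=C/C(=O)CC
F2 | step 5 | allyl (2S)-2-[(1R,4S)-1-methyl-2-{[(1S)-1-phenylethyl]imino}-4-(prop-1-en-2-yl)cyclohexyl]-4-oxohexanoate | C=C(C)[C@H]1CC[C@](C)([C@H](CC(=O)CC)C(=O)OCC=C)C(=N[C@@H](C)c2ccccc2)C1
F3 | step 5 | allyl (2S)-2-[(1R,4S)-1-methyl-2-oxo-4-(prop-1-en-2-yl)cyclohexyl]-4-oxohexanoate | C=C(C)[C@H]1CC[C@](C)([C@H](CC(=O)CC)C(=O)OCC=C)C(=O)C1
F4 | step 5 | allyl (1S,6S,8aR)-4,8a-dimethyl-3-oxo-6-(prop-1-en-2-yl)-1,2,3,5,6,7,8,8a-octahydronaphthalene-1-carboxylate | C=C(C)[C@H]1CC[C@]2(C)[C@@H](C(=O)OCC=C)CC(=O)C(C)=C2C1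
F5 | step 5 | (1S,6S,8aR)-4,8a-dimethyl-3-oxo-6-(prop-1-en-2-yl)-1,2,3,5,6,7,8,8a-octahydronaphthalene-1-carboxylic acid | C=C(C)[C@H]1CC[C@]2(C)[C@@H](C(=O)O)CC(=O)C(C)=C2C1
F6 | step 7 | (1S,3R,6S,8aR)-3-(formyloxy)-N-methoxy-N,4,8a-trimethyl-6-(prop-1-en-2-yl)-1,2,3,5,6,7,8,8a-octahydronaphthalene-1-carboxamide | C=C(C)[C@H]1CC[C@]2(C)[C@@H](C(=O)N(C)OC)C[C@@H](OC=O)C(C)=C2C1
F7 | step 9 | [(1S,4S,4aS,6S,8aR)-4-hydroxy-4,8a-dimethyl-6-(prop-1-en-2-yl)decahydronaphthalen-1-yl]methanol | C=C(C)[C@H]1CC[C@]2(C)[C@@H](CO)CC[C@](C)(O)[C@H]2C1
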